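**Retrosynthetic overview**
1. The target is two (3R,4S)-trans-4-oxy-6,8-dihydroxy-7-methoxy-3-methylisochroman-1-ones joined C4–O–C6' (primed locants = the half with the free C4'–OH). The ether is cut first: it is made last by Mitsunobu inversion of a cis-(3R,4R)-4-hydroxy lactone (10) with the C6'-phenol of the trans series (12). Compound 12 is 10 after a Mitsunobu inversion with formic acid, so one monomer feeds both halves.
2. Key cut: in the lactone ring (C1, O2, C3, C4, C4a, C8a) the bonds C1–C8a and O2–C3 are cut together, which excises CO2. Forward, CO2 is stitched between aryl C8a (C–Br to C–Li) and the vinyl group of an (S)-aryl vinyl carbinol by carboxylation and 6-exo iodolactonization in one flask; C–I reduction then gives the C3 methyl.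
3. Enabling feature: C8a is ortho to C4a, which carries the C4(OH)–C3 chain (a 2-allylbenzoate array), so a carboxylate on C8a reaches C3 through a six-membered ring. In the 3,5-dioxygenated 4-methoxyphenyl precursor the two ring CH positions (future C5 and C8a) are equivalent, so the halogen marking C8a needs no regiocontrol. Later the C8–OH···O=C1 hydrogen bond distinguishes C8–OH from C6–OH.
4. Stereochemistry: C4 comes from one catalytic asymmetric vinylation of an aldehyde; C3 is relayed from C4 in the key step; C4 is then inverted once in each half (formate in the primed half, aryl ether in the unprimed half).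
5. Ring order: benzene ring bought (methyl 4-O-methylgallate) → lactone ring (step 6, serving both halves) → ether union (step 10) → global deprotection (step 11).

Key step: step 6

Remark: methyl 3,5-dihydroxy-4-methoxybenzoate is taken as commercial, and (−)-DAIB is assumed to direct the vinyl group to the same aldehyde face as in its dialkylzinc additions, which gives (S)-6.

**Step 1**
Reactants: 1 methyl 3,5-dihydroxy-4-methoxybenzoate
Product: 2 methyl 4-methoxy-3,5-bis(methoxymethoxy)benzoate
Conditions: MOMCl (2.5 equiv), i-Pr2NEt, CH2Cl2, 0 °C to rt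
Reagents that add atoms: chloromethyl methyl ether, COCCl
Why: O-alkylation of both phenols (Williamson-type acetal formation) should be clean, and the MOM ethers tolerate the later organolithium, hydride, radical and Mitsunobu steps and leave with acid.

**Step 2**
Reactants: 2 methyl 4-methoxy-3,5-bis(methoxymethoxy)benzoate
Product: 3 methyl 2-bromo-4-methoxy-3,5-bis(methoxymethoxy)benzoate
Conditions: NBS (1.05 equiv), MeCN, 0 °C to rt
Reagents that add atoms: N-bromosuccinimide, O=C1CCC(=O)N1Br
Why: Electrophilic aromatic bromination can give only one monobromide because the two free ring positions are equivalent (each ortho to one OMOM and para to the other), and the ester-deactivated product should resist a second bromination.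

**Step 3**
Reactants: 3 methyl 2-bromo-4-methoxy-3,5-bis(methoxymethoxy)benzoate
Product: 4 [2-bromo-4-methoxy-3,5-bis(methoxymethoxy)phenyl]methanol
Conditions: DIBAL-H (2.5 equiv), CH2Cl2, −78 to 0 °C; aq. KNaC4H4O6
Reagents that add atoms: none
Why: Hydride reduction of the ester to the primary alcohol should leave the aryl bromide and the acetals untouched at this temperature.

**Step 4**
Reactants: 4 [2-bromo-4-methoxy-3,5-bis(methoxymethoxy)phenyl]methanol
Product: 5 2-bromo-4-methoxy-3,5-bis(methoxymethoxy)benzaldehyde
Conditions: MnO2 (activated, excess), CH2Cl2, rt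
Reagents that add atoms: none
Why: Selective benzylic alcohol oxidation under neutral heterogeneous conditions should stop at the aldehyde and keep the MOM ethers.

**Step 5**
Reactants: 5 2-bromo-4-methoxy-3,5-bis(methoxymethoxy)benzaldehyde
Product: 6 (1S)-1-[2-bromo-4-methoxy-3,5-bis(methoxymethoxy)phenyl]prop-2-en-1-ol
Conditions: Zn(CH=CH2)2 (1.5 equiv), (−)-DAIB [(2S)-3-exo-(dimethylamino)isoborneol, 5 mol %], toluene, 0 °C; aq. NH4Cl
Reagents that add atoms: divinylzinc, C=C[Zn]C=C
Why: Amino-alcohol-catalysed enantioselective addition of a diorganozinc to an aryl aldehyde (Noyori-type DAIB catalysis) should deliver the vinyl group to one aldehyde face through the chiral zinc aminoalkoxide, setting the (S)-carbinol, the only stereocentre of the route set by a catalyst.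

**Step 6**
Reactants: 6 (1S)-1-[2-bromo-4-methoxy-3,5-bis(methoxymethoxy)phenyl]prop-2-en-1-ol
Product: 9 (3S,4R)-4-hydroxy-3-(iodomethyl)-7-methoxy-6,8-bis(methoxymethoxy)-3,4-dihydro-1H-isochromen-1-one, via aryllithium alkoxide 7 (not isolated), via lithium hydroxybenzoate 8 (not isolated)
Conditions: n-BuLi (2.1 equiv), THF, −78 °C; CO2 (g), −78 to 0 °C; sat. aq. NaHCO3, 0 °C, 30 min; then I2 (2.5 equiv), 0 °C, dark
Reagents that add atoms: carbon dioxide, O=C=O; iodine, II
Why: Deprotonation of the carbinol and Br–Li exchange at the only C–Br bond give an aryllithium chelated by the neighbouring OMOM and alkoxide oxygens; CO2 capture builds the C1–C8a bond, and the carboxylate, never acidified, then adds to the I2-activated vinyl group to build the O2–C3 bond. The closest known reactions are the carboxylation of ortho-lithiated benzylic alkoxides and the iodolactonization of 2-allylbenzoic acids to 3-(iodomethyl)isochroman-1-ones; telescoping them avoids the free hydroxy acid, which would close to the five-membered 3-vinylphthalide on acidification. The lactone ring (C1, O2, C3, C4, C4a, C8a) closes in the 6-exo-trig mode with Markovnikov attack of oxygen at the internal alkene carbon C3, the 7-endo alternative being disfavoured on both counts. The new stereocentre C3 is controlled by the C4 carbinol: in the kinetic cyclization the allylic hydroxyl should lie in the alkene plane (inside-alkoxy model) while the carboxylate attacks anti to the iodonium, so the product carries CH2I pseudo-equatorial and C4–OH pseudo-axial, away from the peri C5–H, which is the 3,4-cis isomer. The step needs this cis facial selectivity, secured by the free allylic OH, and capture of the iodonium by the carboxylate and not by the hemicarbonate formed from the alkoxide and CO2, secured by hydrolysing the latter in aqueous NaHCO3 before iodine is added.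

**Step 7**
Reactants: 9 (3S,4R)-4-hydroxy-3-(iodomethyl)-7-methoxy-6,8-bis(methoxymethoxy)-3,4-dihydro-1H-isochromen-1-one
Product: 10 (3R,4R)-4-hydroxy-7-methoxy-6,8-bis(methoxymethoxy)-3-methyl-3,4-dihydro-1H-isochromen-1-one (3,4-cis)
Conditions: Bu3SnH (1.3 equiv), AIBN (cat.), toluene, 80 °C
Reagents that add atoms: none
Why: Radical-chain dehalogenation of the primary iodide should outrun any 1,2-acyloxy shift and touches no stereocentre (the C3 descriptor changes from S to R only because CH2I becomes CH3).

**Step 8**
Reactants: 10 (3R,4R)-4-hydroxy-7-methoxy-6,8-bis(methoxymethoxy)-3-methyl-3,4-dihydro-1H-isochromen-1-one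
Product: 11 (3R,4S)-7-methoxy-6,8-bis(methoxymethoxy)-3-methyl-1-oxo-3,4-dihydro-1H-isochromen-4-yl formate (3,4-trans)
Conditions: HCO2H (3 equiv), PPh3, DIAD, THF, 0 °C to rt
Reagents that add atoms: formic acid, OC=O
Why: Mitsunobu esterification should invert C4 (4R to 4S) by SN2 attack of formate on the face anti to the cis C3 methyl, the ortho lactone carbonyl disfavouring ionization of the benzylic oxyphosphonium; the formate also protects the C4 oxygen.

**Step 9**
Reactants: 11 (3R,4S)-7-methoxy-6,8-bis(methoxymethoxy)-3-methyl-1-oxo-3,4-dihydro-1H-isochromen-4-yl formate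
Product: 12 (3R,4S)-6,8-dihydroxy-7-methoxy-3-methyl-1-oxo-3,4-dihydro-1H-isochromen-4-yl formate
Conditions: Me3SiBr (2.5 equiv), CH2Cl2, −30 °C; pH 7 NaH2PO4/Na2HPO4 buffer
Reagents that add atoms: none
Why: Silyl-bromide cleavage of the aryl methoxymethyl acetals under aprotic, non-nucleophilic conditions should spare the formate, the lactone and the aryl methyl ether, the aryl silyl ethers hydrolysing on work-up.

**Step 10**
Reactants: 10 (3R,4R)-4-hydroxy-7-methoxy-6,8-bis(methoxymethoxy)-3-methyl-3,4-dihydro-1H-isochromen-1-one (1.3 equiv); 12 (3R,4S)-6,8-dihydroxy-7-methoxy-3-methyl-1-oxo-3,4-dihydro-1H-isochromen-4-yl formate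
Product: 13 (3R,4S)-8-hydroxy-7-methoxy-6-{[(3R,4S)-7-methoxy-6,8-bis(methoxymethoxy)-3-methyl-1-oxo-3,4-dihydro-1H-isochromen-4-yl]oxy}-3-methyl-1-oxo-3,4-dihydro-1H-isochromen-4-yl formate
Conditions: PPh3, DIAD (slow addition), toluene–THF, 0 °C to rt
Reagents that add atoms: none
Why: Mitsunobu aryl ether formation should invert C4 of 10 (4R to 4S) and occur only at the C6 hydroxyl of 12, which is free and para to the lactone carbonyl, whereas the C8 hydroxyl is locked in a hydrogen bond to C1=O (as in the para-selective O-alkylation of 2,4-dihydroxybenzoates) and the carbinol of 12 is masked as the formate.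

**Step 11**
Reactants: 13 (3R,4S)-8-hydroxy-7-methoxy-6-{[(3R,4S)-7-methoxy-6,8-bis(methoxymethoxy)-3-methyl-1-oxo-3,4-dihydro-1H-isochromen-4-yl]oxy}-3-methyl-1-oxo-3,4-dihydro-1H-isochromen-4-yl formate
Product: 14 (3R,4S)-4,8-dihydroxy-6-{[(3R,4S)-6,8-dihydroxy-7-methoxy-3-methyl-1-oxo-3,4-dihydro-1H-isochromen-4-yl]oxy}-7-methoxy-3-methyl-3,4-dihydro-1H-isochromen-1-one (target)
Conditions: HCl (1.25 M in MeOH), 0 °C to rt
Reagents that add atoms: none
Why: Acid-catalysed methanolysis should remove both aryl MOM acetals and the formate in one operation, while the di-ortho-substituted aryl lactones resist acyl attack and the ortho carbonyl disfavours ionization of either benzylic C4–O bond, so no stereocentre is disturbed.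

**Compound list**
1 | methyl 3,5-dihydroxy-4-methoxybenzoate | COC(=O)c1cc(O)c(OC)c(O)c1 | starting material
2 | methyl 4-methoxy-3,5-bis(methoxymethoxy)benzoate | COC(=O)c1cc(OCOC)c(OC)c(OCOC)c1 | intermediate
3 | methyl 2-bromo-4-methoxy-3,5-bis(methoxymethoxy)benzoate | COC(=O)c1cc(OCOC)c(OC)c(OCOC)c1Br | intermediate
4 | [2-bromo-4-methoxy-3,5-bis(methoxymethoxy)phenyl]methanol | OCc1cc(OCOC)c(OC)c(OCOC)c1Br | intermediate
5 | 2-bromo-4-methoxy-3,5-bis(methoxymethoxy)benzaldehyde | O=Cc1cc(OCOC)c(OC)c(OCOC)c1Br | intermediate
6 | (1S)-1-[2-bromo-4-methoxy-3,5-bis(methoxymethoxy)phenyl]prop-2-en-1-ol | C=C[C@H](O)c1cc(OCOC)c(OC)c(OCOC)c1Br | intermediate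
7 | lithium (1S)-1-[2-lithio-4-methoxy-3,5-bis(methoxymethoxy)phenyl]prop-2-en-1-olate (aryllithium alkoxide) | C=C[C@H](O[Li])c1cc(OCOC)c(OC)c(OCOC)c1[Li] | intermediate
8 | lithium 6-[(1S)-1-hydroxyprop-2-en-1-yl]-3-methoxy-2,4-bis(methoxymethoxy)benzoate (lithium hydroxybenzoate) | C=C[C@H](O)c1cc(OCOC)c(OC)c(OCOC)c1C(=O)[O-].[Li+] | intermediate
9 | (3S,4R)-4-hydroxy-3-(iodomethyl)-7-methoxy-6,8-bis(methoxymethoxy)-3,4-dihydro-1H-isochromen-1-one | COc1c(OCOC)cc2c(c1OCOC)C(=O)O[C@H](CI)[C@@H]2O | intermediate
10 | (3R,4R)-4-hydroxy-7-methoxy-6,8-bis(methoxymethoxy)-3-methyl-3,4-dihydro-1H-isochromen-1-one | COc1c(OCOC)cc2c(c1OCOC)C(=O)O[C@H](C)[C@@H]2O | intermediate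
11 | (3R,4S)-7-methoxy-6,8-bis(methoxymethoxy)-3-methyl-1-oxo-3,4-dihydro-1H-isochromen-4-yl formate | COc1c(OCOC)cc2c(c1OCOC)C(=O)O[C@H](C)[C@H]2OC=O | intermediate
12 | (3R,4S)-6,8-dihydroxy-7-methoxy-3-methyl-1-oxo-3,4-dihydro-1H-isochromen-4-yl formate | COc1c(O)cc2c(c1O)C(=O)O[C@H](C)[C@H]2OC=O | intermediate
13 | (3R,4S)-8-hydroxy-7-methoxy-6-{[(3R,4S)-7-methoxy-6,8-bis(methoxymethoxy)-3-methyl-1-oxo-3,4-dihydro-1H-isochromen-4-yl]oxy}-3-methyl-1-oxo-3,4-dihydro-1H-isochromen-4-yl formate | COc1c(OCOC)cc2c(c1OCOC)C(=O)O[C@H](C)[C@H]2Oc1cc2c(c(O)c1OC)C(=O)O[C@H](C)[C@H]2OC=O | intermediate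
14 | (3R,4S)-4,8-dihydroxy-6-{[(3R,4S)-6,8-dihydroxy-7-methoxy-3-methyl-1-oxo-3,4-dihydro-1H-isochromen-4-yl]oxy}-7-methoxy-3-methyl-3,4-dihydro-1H-isochromen-1-one | COc1c(O)cc2c(c1O)C(=O)O[C@H](C)[C@H]2Oc1cc2c(c(O)c1OC)C(=O)O[C@H](C)[C@H]2O | target

**Step count**
Total steps: 11. Longest linear sequence: 11 steps (1 → 14; compound 10 is used twice, once directly in step 10 and once by way of 11 and 12).

**Steps most likely to fail**

Step 6. What may go wrong: incomplete facial discrimination in the iodocyclization, so that the C3 epimer is carried along, and partial capture of the iodonium by the hemicarbonate oxygen. The fallback replaces the substrate-controlled relay by a catalyst-controlled reset. It sets out from 10, taken on after step 7 as its mixture with the C3 epimer. Dess–Martin oxidation of the C4 carbinol would give 7-methoxy-6,8-bis(methoxymethoxy)-3-methyl-1H-isochromene-1,4(3H)-dione F1, whose C3 centre (alpha to the ketone and carrying the acyloxy group) epimerises readily. Asymmetric transfer hydrogenation under dynamic kinetic resolution with RuCl[(S,S)-TsDPEN](p-cymene) and HCO2H–Et3N should then set C4 by catalyst control and C3 through the cis preference known for such reductions of alpha-substituted cyclic aryl ketones. It comes back at 10 as the single (3R,4R) isomer.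

Step 10. What may go wrong: slow capture of the hindered C4 oxyphosphonium by the ortho-methoxy phenol, so that alkylation of the reduced azodicarboxylate or anti-elimination toward the 3-methylisocoumarin takes over. The fallback separates activation from displacement. It sets out from 10. Sulfonylation with (MeSO2)2O and pyridine at −20 °C (no chloride present, hence retention) would give (3R,4R)-7-methoxy-6,8-bis(methoxymethoxy)-3-methyl-1-oxo-3,4-dihydro-1H-isochromen-4-yl methanesulfonate F2. Williamson displacement by the cesium phenoxide of 12 (one equivalent of Cs2CO3, DMF, 0 °C to rt, the chelated C8 hydroxyl remaining un-ionised) should proceed with inversion and comes back at 13.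

Step 5. What may go wrong: erosion of enantioselectivity by uncatalysed or salt-promoted vinyl transfer. The fallback replaces asymmetric catalysis by resolution. It sets out from 5. Vinylmagnesium bromide (THF, −78 °C) would give racemic 1-[2-bromo-4-methoxy-3,5-bis(methoxymethoxy)phenyl]prop-2-en-1-ol F3. Lipase-catalysed acylative kinetic resolution (Burkholderia cepacia lipase, vinyl acetate, MTBE) should acetylate the (R)-enantiomer to (1R)-1-[2-bromo-4-methoxy-3,5-bis(methoxymethoxy)phenyl]prop-2-en-1-yl acetate F4 (Kazlauskas rule, aryl large and vinyl medium) and leave the (S)-alcohol, which comes back at 6.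

**Further compounds**
F1 | step 6 | 7-methoxy-6,8-bis(methoxymethoxy)-3-methyl-1H-isochromene-1,4(3H)-dione | COc1c(OCOC)cc2c(c1OCOC)C(=O)OC(C)C2=O
F2 | step 10 | (3R,4R)-7-methoxy-6,8-bis(methoxymethoxy)-3-methyl-1-oxo-3,4-dihydro-1H-isochromen-4-yl methanesulfonate | COc1c(OCOC)cc2c(c1OCOC)C(=O)O[C@H](C)[C@@H]2OS(C)(=O)=O
F3 | step 5 | rac-1-[2-bromo-4-methoxy-3,5-bis(methoxymethoxy)phenyl]prop-2-en-1-ol | C=CC(O)c1cc(OCOC)c(OC)c(OCOC)c1Br
F4 | step 5 | (1R)-1-[2-bromo-4-methoxy-3,5-bis(methoxymethoxy)phenyl]prop-2-en-1-yl acetate | C=C[C@@H](OC(C)=O)c1cc(OCOC)c(OC)c(OCOC)c1Br
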